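The coupling partner is what I count in the dusk flask, the one asked about, because it is charged below the substrate, 0.090 M against 0.10 M, which makes it the limiting reagent.

| setting | dusk | dawn | flask |
|---|---|---|---|
| substrate | 0.10 M | 0.067 M | 0.10 M |
| coupling partner | 0.090 M | 0.090 M | 0.0900 M |
| remark | the very flask that is asked about, followed so far | run made earlier |  |
| time |  |  | 50 min |

| run | time / min | tris adduct / % | double product / % |
|---|---|---|---|
| dusk | 3.00 | 0.3 | 1.4 |
| dusk | 6.00 | 1.0 | 1.6 |
| dusk | 10.0 | 1.9 | 3.9 |
| dusk | 12.0 | 2.3 | 4.4 |
| dusk | 15.0 | 2.3 | 4.5 |
| dusk | 20.0 | 2.8 | 4.5 |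
| dawn | 2.50 | 0.1 | 1.5 |
| dawn | 6.00 | 2.6 | 3.6 |
| dawn | 12.0 | 4.8 | 6.5 |
| dawn | 20.0 | 5.8 | 6.1 |
| dawn | 25.0 | 7.5 | 8.2 |
| dawn | 40.0 | 9.0 | 7.8 |

(each reading ± 0.5 percentage points)

- reactions considered so far: substrate + coupling partner -> first product; coupling partner + first product -> double product; coupling partner + double product -> tris adduct; coupling partner + tris adduct -> tetra adduct

- concentration of tris adduct at 50 min, in M
- concentration of double product at 50 min, in M
- concentration of substrate at 50 min, in M
- concentration of first product at 50 min, in M

One thing looks wrong. The dawn flask has less substrate and the same partner, yet at 20.0 min it reads more tris adduct, 0.00389 M against 0.00280 M in the dusk flask.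

Partner goes to substrate or to the followers, and their share grows as substrate falls and first product builds. Each substrate molecule turned takes one partner, and each later step takes one more, so I keep a ledger:

overdraft = c(double product) + 2 c(tris adduct) + 3 c(tetra adduct)

c(substrate) = substrate charged − partner charged + overdraft + c(partner left)

The dawn flask charges 0.0230 M more partner than substrate, and its overdraft, with tetra adduct uncounted, reads 0.0173 M at 40.0 min. The dusk flask needs none to use its partner.

Double product in the dusk flask reads flat from 12.0 min, so I take its partner as nearly used, and I leave tetra adduct uncounted. The last dusk readings then give: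

overdraft = 0.00450 M + 2 × 0.00280 M = 0.0101 M

This overdraft gives, at 50 min:

c(substrate) = 0.10 M − 0.0900 M + 0.0101 M = 0.0201 M

c(first product) = 0.0726 M

I hold tris adduct and double product at their readings. The forecast says 0.0035 M tris adduct, 0.0046 M double product, 0.027 M substrate and 0.063 M first product, higher than mine in substrate, and for the substrate left over it gives the ground that “the partner is limiting and second-step losses waste it”.

The flask gives 0.00227 M tris adduct, 0.00475 M double product, 0.0198 M substrate and 0.0731 M first product, with 0.0720% of its partner left.

    substrate + coupling partner → first product (k = 0.0682 M⁻¹ s⁻¹)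
    coupling partner + first product → double product (k = 0.00629 M⁻¹ s⁻¹)
    coupling partner + double product → tris adduct (k = 0.0500 M⁻¹ s⁻¹)
    coupling partner + tris adduct → tetra adduct (k = 0.00865 M⁻¹ s⁻¹)

The neighbour flask keeps the substrate charge and the time but takes 0.22 M of partner, 0.120 M above the substrate. At 50 min it holds 0.00712 M of partner, so the ledger asks for an overdraft of 0.113 M. Its contents supply 0.113 M, with tris adduct at 0.0286 M, and its substrate stands at 1.30 × 10⁻⁵ M.

Readings and results are calculated with constants of no real substance, and the scatter is random.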